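## Retrosynthetic overview

1. The aroyl C8–C(=O) bond is made last: ortho-lithiation of the finished chroman between O1 and O7, addition to aldehyde 21, then MnO2.
2. The C6–CH2 bond comes from the C6 aryllithium and iodide 7; its stereocentre is C4 of (R)-limonene (1 → 2 → 3 → 4 → 7, one carbon excised).
3. Pyran ring C is the only ring formed (rings A and B are bought): aryl Grignard/CuI opening of methyl (R)-glycidate 11, MeMgBr, then acid closes O1–C2 through the tertiary cation with the C3–O bond untouched.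
4. The arene is 5-methoxyresorcinol 8, dibrominated para to each OH to mark C4a and C6.
5. Order: ring C first (acid is used only before the 1,1-disubstituted alkenes arrive), then the side chain, then the aroyl group, then fluoride deprotection.

Assumption: commercial (+)-limonene 1,2-oxide is used as its cis/trans mixture; both epoxide carbons become carbonyl carbons in step 1, so only C4 (R) matters.

## Route

Step 1
Reactants: 1 (4R)-limonene 1,2-oxide
Product: 2 (3R)-6-oxo-3-(prop-1-en-2-yl)heptanal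
Conditions: H5IO6, THF/H2O, 0 → 23 °C
Reagents that add atoms: water, O
Why: Periodic acid hydrolyses the trisubstituted epoxide and cleaves the diol (Malaprade glycol cleavage) without touching the isopropenyl group, so C4 of (R)-limonene is carried over unchanged as C3.

Step 2
Reactants: 2 (3R)-6-oxo-3-(prop-1-en-2-yl)heptanal
Product: 3 (3R)-6-oxo-3-(prop-1-en-2-yl)heptanoic acid
Conditions: NaClO2, NaH2PO4, 2-methylbut-2-ene, t-BuOH/H2O, 0 → 23 °C
Reagents that add atoms: NaClO2, [Na+].[O-]Cl=O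
Why: Pinnick oxidation takes only the aldehyde to the acid, the scavenger protects the alkene from HOCl, and the stereocentre is not alpha to a carbonyl so it cannot epimerise.

Step 3
Reactants: 3 (3R)-6-oxo-3-(prop-1-en-2-yl)heptanoic acid
Product: 4 (3R)-6-methyl-3-(prop-1-en-2-yl)hept-6-enoic acid
Conditions: Ph3PCH3Br (2.5 equiv), KOtBu (3.5 equiv), THF, 0 → 23 °C; then aq. HCl
Reagents that add atoms: methyltriphenylphosphonium bromide, C[P+](c1ccccc1)(c1ccccc1)c1ccccc1.[Br-]
Why: Wittig methylenation of the ketone proceeds on the potassium carboxylate, which is inert to the ylide, and leaves the stereocentre untouched.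

Step 4
Reactants: 4 (3R)-6-methyl-3-(prop-1-en-2-yl)hept-6-enoic acid
Product: 7 (3S)-3-(iodomethyl)-2,6-dimethylhepta-1,6-diene, via acid chloride 5 (not isolated), via Barton ester 6 (not isolated)
Conditions: (COCl)2, DMF (cat.), CH2Cl2, 0 → 23 °C; then sodium pyridine-2-thiolate 1-oxide (C5H4NNaOS), DMAP (cat.), CHI3, PhH, 80 °C, hν (W lamp)
Reagents that add atoms: iodoform, IC(I)I
Why: Barton radical decarboxylation with iodoform as iodine-atom donor traps the primary radical much faster than it can cyclise onto the remote alkene; the stereocentre is one carbon away and keeps its geometry (the descriptor becomes S only because CH2I outranks isopropenyl).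

Step 5
Reactants: 8 5-methoxybenzene-1,3-diol
Product: 9 4,6-dibromo-5-methoxybenzene-1,3-diol
Conditions: NBS (2.05 equiv), MeCN, −20 → 0 °C
Reagents that add atoms: N-bromosuccinimide, O=C1CCC(=O)N1Br
Why: Electrophilic aromatic bromination goes para to each free hydroxyl (C4 and C6), as with resorcinol and orcinol, leaving the doubly flanked C2–H.

Step 6
Reactants: 9 4,6-dibromo-5-methoxybenzene-1,3-diol
Product: 10 1,3-dibromo-2-methoxy-4,6-bis(methoxymethoxy)benzene
Conditions: MOMCl (2.5 equiv), iPr2NEt, CH2Cl2, 0 → 23 °C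
Reagents that add atoms: chloromethyl methyl ether, COCCl
Why: O-Alkylation of both phenols gives acetal ethers that survive organolithium and Grignard reagents and later come off with acid.

Step 7
Reactants: 10 1,3-dibromo-2-methoxy-4,6-bis(methoxymethoxy)benzene; 11 methyl (2R)-oxirane-2-carboxylate
Product: 15 (2R)-1-[3-bromo-2-methoxy-4,6-bis(methoxymethoxy)phenyl]-3-methylbutane-2,3-diol, via aryllithium 12 (not isolated), via aryl Grignard 13 (not isolated), via hydroxy ester 14 (not isolated)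
Conditions: n-BuLi (1.05 equiv), THF, −78 °C; MgBr2·OEt2; CuI (10 mol %), 11, −40 °C; then MeMgBr (4 equiv), −40 → 0 °C
Reagents that add atoms: methylmagnesium bromide, C[Mg]Br
Why: Single bromine–lithium exchange on the symmetric dibromide, then copper-catalysed SN2 opening of the glycidate at its CH2 carbon and double Grignard addition to the ester; the carbinol stereocentre is the untouched C2 of the bought (R)-glycidate.

Step 8
Reactants: 15 (2R)-1-[3-bromo-2-methoxy-4,6-bis(methoxymethoxy)phenyl]-3-methylbutane-2,3-diol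
Product: 17 (3R)-6-bromo-5-methoxy-2,2-dimethyl-3,4-dihydro-2H-chromene-3,7-diol, via resorcinol diol 16 (not isolated)
Conditions: p-TsOH·H2O, MeOH, 60 °C; then PhMe, 80 °C
Reagents that add atoms: none
Why: Acid removes both MOM acetals and ionises the tertiary alcohol, and the only ortho phenol captures the cation in a 6-ring cyclodehydration (SN1); the C3–O bond is never broken, so C3 stays R.

Step 9
Reactants: 17 (3R)-6-bromo-5-methoxy-2,2-dimethyl-3,4-dihydro-2H-chromene-3,7-diol
Product: 18 (3R)-6-bromo-5-methoxy-2,2-dimethyl-7-{[2-(trimethylsilyl)ethoxy]methoxy}-3,4-dihydro-2H-chromen-3-ol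
Conditions: SEMCl (1.1 equiv), iPr2NEt, CH2Cl2, 0 °C
Reagents that add atoms: 2-(trimethylsilyl)ethoxymethyl chloride, C[Si](C)(C)CCOCCl
Why: The phenol is far more acidic than the secondary alcohol and is alkylated selectively; the SEM ether is an ortho-directing group that is later removed by fluoride rather than acid.

Step 10
Reactants: 18 (3R)-6-bromo-5-methoxy-2,2-dimethyl-7-{[2-(trimethylsilyl)ethoxy]methoxy}-3,4-dihydro-2H-chromen-3-ol; 7 (3S)-3-(iodomethyl)-2,6-dimethylhepta-1,6-diene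
Product: 20 (3R)-5-methoxy-2,2-dimethyl-6-[(2R)-5-methyl-2-(prop-1-en-2-yl)hex-5-en-1-yl]-7-{[2-(trimethylsilyl)ethoxy]methoxy}-3,4-dihydro-2H-chromen-3-ol, via dilithio species 19 (not isolated)
Conditions: t-BuLi (3.1 equiv), THF, −78 °C; then CuI (10 mol %), 7, −78 → 23 °C
Reagents that add atoms: none
Why: Alkoxide formation and bromine–lithium exchange give an aryllithium flanked by two ether oxygens, which is alkylated by the primary iodide (copper-catalysed SN2) without touching either stereocentre.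

Step 11
Reactants: 20 (3R)-5-methoxy-2,2-dimethyl-6-[(2R)-5-methyl-2-(prop-1-en-2-yl)hex-5-en-1-yl]-7-{[2-(trimethylsilyl)ethoxy]methoxy}-3,4-dihydro-2H-chromen-3-ol; 21 3-[(tert-butyldimethylsilyl)oxy]benzaldehyde
Product: 23 (3R)-8-[{3-[(tert-butyldimethylsilyl)oxy]phenyl}(hydroxy)methyl]-5-methoxy-2,2-dimethyl-6-[(2R)-5-methyl-2-(prop-1-en-2-yl)hex-5-en-1-yl]-7-{[2-(trimethylsilyl)ethoxy]methoxy}-3,4-dihydro-2H-chromen-3-ol (both carbinol epimers), via aryllithium 22 (not isolated)
Conditions: n-BuLi (2.4 equiv), TMEDA, THF, 0 °C; then 21, −78 → 0 °C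
Reagents that add atoms: none
Why: Directed ortho-metalation at the only remaining ring A C–H (between the SEM ether and the ring oxygen), then 1,2-addition to the aldehyde; the new carbinol centre is removed in step 12.

Step 12
Reactants: 23 the benzhydrol from step 11
Product: 24 {3-[(tert-butyldimethylsilyl)oxy]phenyl}[(3R)-3-hydroxy-5-methoxy-2,2-dimethyl-6-[(2R)-5-methyl-2-(prop-1-en-2-yl)hex-5-en-1-yl]-7-{[2-(trimethylsilyl)ethoxy]methoxy}-3,4-dihydro-2H-chromen-8-yl]methanone
Conditions: MnO2 (excess), CH2Cl2, 23 °C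
Reagents that add atoms: none
Why: Manganese dioxide oxidises only the doubly benzylic alcohol and leaves the aliphatic C3 carbinol and the alkenes alone.

Step 13
Reactants: 24 the protected benzophenone from step 12
Product: 25 [(3R)-3,7-dihydroxy-5-methoxy-2,2-dimethyl-6-[(2R)-5-methyl-2-(prop-1-en-2-yl)hex-5-en-1-yl]-3,4-dihydro-2H-chromen-8-yl](3-hydroxyphenyl)methanone
Conditions: TBAF (6 equiv), THF/DMPU, 60 °C; aq. NH4Cl
Reagents that add atoms: none
Why: Fluoride desilylation cleaves the aryl TBS ether and the SEM acetal (loss of ethene and formaldehyde) under non-acidic conditions, so the phenol next to the isopropenyl group cannot cyclise.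

## Compound list

1 | (4R)-1-methyl-4-(prop-1-en-2-yl)-7-oxabicyclo[4.1.0]heptane, (+)-limonene 1,2-oxide, cis/trans mixture | CC12OC1C[C@@H](CC2)C(C)=C | starting material
2 | (3R)-6-oxo-3-(prop-1-en-2-yl)heptanal | O=CC[C@@H](CCC(C)=O)C(C)=C | intermediate
3 | (3R)-6-oxo-3-(prop-1-en-2-yl)heptanoic acid | OC(=O)C[C@@H](CCC(C)=O)C(C)=C | intermediate
4 | (3R)-6-methyl-3-(prop-1-en-2-yl)hept-6-enoic acid | OC(=O)C[C@@H](CCC(C)=C)C(C)=C | intermediate
5 | (3R)-6-methyl-3-(prop-1-en-2-yl)hept-6-enoyl chloride | ClC(=O)C[C@@H](CCC(C)=C)C(C)=C | intermediate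
6 | 2-sulfanylidenepyridin-1(2H)-yl (3R)-6-methyl-3-(prop-1-en-2-yl)hept-6-enoate (Barton ester) | O=C(ON1C=CC=CC1=S)C[C@@H](CCC(C)=C)C(C)=C | intermediate
7 | (3S)-3-(iodomethyl)-2,6-dimethylhepta-1,6-diene | IC[C@@H](CCC(C)=C)C(C)=C | intermediate
8 | 5-methoxybenzene-1,3-diol | COc1cc(O)cc(O)c1 | starting material
9 | 4,6-dibromo-5-methoxybenzene-1,3-diol | COc1c(Br)c(O)cc(O)c1Br | intermediate
10 | 1,3-dibromo-2-methoxy-4,6-bis(methoxymethoxy)benzene | COCOc1cc(OCOC)c(Br)c(OC)c1Br | intermediate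
11 | methyl (2R)-oxirane-2-carboxylate, methyl (R)-glycidate | COC(=O)[C@H]1CO1 | starting material
12 | [3-bromo-2-methoxy-4,6-bis(methoxymethoxy)phenyl]lithium | [Li]c1c(OCOC)cc(OCOC)c(Br)c1OC | intermediate
13 | bromido[3-bromo-2-methoxy-4,6-bis(methoxymethoxy)phenyl]magnesium | Br[Mg]c1c(OCOC)cc(OCOC)c(Br)c1OC | intermediate
14 | methyl (2R)-3-[3-bromo-2-methoxy-4,6-bis(methoxymethoxy)phenyl]-2-hydroxypropanoate | COC(=O)[C@H](O)Cc1c(OCOC)cc(OCOC)c(Br)c1OC | intermediate
15 | (2R)-1-[3-bromo-2-methoxy-4,6-bis(methoxymethoxy)phenyl]-3-methylbutane-2,3-diol | CC(C)(O)[C@H](O)Cc1c(OCOC)cc(OCOC)c(Br)c1OC | intermediate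
16 | (2R)-1-(3-bromo-4,6-dihydroxy-2-methoxyphenyl)-3-methylbutane-2,3-diol | CC(C)(O)[C@H](O)Cc1c(O)cc(O)c(Br)c1OC | intermediate
17 | (3R)-6-bromo-5-methoxy-2,2-dimethyl-3,4-dihydro-2H-chromene-3,7-diol | COc1c(Br)c(O)cc2OC(C)(C)[C@H](O)Cc12 | intermediate
18 | (3R)-6-bromo-5-methoxy-2,2-dimethyl-7-{[2-(trimethylsilyl)ethoxy]methoxy}-3,4-dihydro-2H-chromen-3-ol | COc1c(Br)c(OCOCC[Si](C)(C)C)cc2OC(C)(C)[C@H](O)Cc12 | intermediate
19 | lithium (3R)-6-lithio-5-methoxy-2,2-dimethyl-7-{[2-(trimethylsilyl)ethoxy]methoxy}-3,4-dihydro-2H-chromen-3-olate | COc1c([Li])c(OCOCC[Si](C)(C)C)cc2OC(C)(C)[C@H](O[Li])Cc12 | intermediate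
20 | (3R)-5-methoxy-2,2-dimethyl-6-[(2R)-5-methyl-2-(prop-1-en-2-yl)hex-5-en-1-yl]-7-{[2-(trimethylsilyl)ethoxy]methoxy}-3,4-dihydro-2H-chromen-3-ol | COc1c(C[C@@H](CCC(C)=C)C(C)=C)c(OCOCC[Si](C)(C)C)cc2OC(C)(C)[C@H](O)Cc12 | intermediate
21 | 3-[(tert-butyldimethylsilyl)oxy]benzaldehyde | CC(C)(C)[Si](C)(C)Oc1cccc(C=O)c1 | starting material
22 | lithium (3R)-8-lithio-5-methoxy-2,2-dimethyl-6-[(2R)-5-methyl-2-(prop-1-en-2-yl)hex-5-en-1-yl]-7-{[2-(trimethylsilyl)ethoxy]methoxy}-3,4-dihydro-2H-chromen-3-olate | COc1c(C[C@@H](CCC(C)=C)C(C)=C)c(OCOCC[Si](C)(C)C)c([Li])c2OC(C)(C)[C@H](O[Li])Cc12 | intermediate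
23 | (3R)-8-[{3-[(tert-butyldimethylsilyl)oxy]phenyl}(hydroxy)methyl]-5-methoxy-2,2-dimethyl-6-[(2R)-5-methyl-2-(prop-1-en-2-yl)hex-5-en-1-yl]-7-{[2-(trimethylsilyl)ethoxy]methoxy}-3,4-dihydro-2H-chromen-3-ol, both carbinol epimers | COc1c(C[C@@H](CCC(C)=C)C(C)=C)c(OCOCC[Si](C)(C)C)c(C(O)c3cccc(O[Si](C)(C)C(C)(C)C)c3)c2OC(C)(C)[C@H](O)Cc12 | intermediate
24 | {3-[(tert-butyldimethylsilyl)oxy]phenyl}[(3R)-3-hydroxy-5-methoxy-2,2-dimethyl-6-[(2R)-5-methyl-2-(prop-1-en-2-yl)hex-5-en-1-yl]-7-{[2-(trimethylsilyl)ethoxy]methoxy}-3,4-dihydro-2H-chromen-8-yl]methanone | COc1c(C[C@@H](CCC(C)=C)C(C)=C)c(OCOCC[Si](C)(C)C)c(C(=O)c3cccc(O[Si](C)(C)C(C)(C)C)c3)c2OC(C)(C)[C@H](O)Cc12 | intermediate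
25 | [(3R)-3,7-dihydroxy-5-methoxy-2,2-dimethyl-6-[(2R)-5-methyl-2-(prop-1-en-2-yl)hex-5-en-1-yl]-3,4-dihydro-2H-chromen-8-yl](3-hydroxyphenyl)methanone | C=C(C)CC[C@H](Cc1c(O)c(C(=O)c2cccc(O)c2)c2c(c1OC)C[C@@H](O)C(C)(C)O2)C(=C)C | target

## Step count and weak points

Total step count: 13.
Longest linear sequence: 9 steps (steps 5–13 from 8). The side-chain branch (steps 1–4) joins at step 10.

Step 4 is the first weak point: a radical iododecarboxylation in the presence of two alkenes, where cyclisation or addition to the alkenes could compete. The fallback drops the iodide and joins the fragments by a nickel-catalysed decarboxylative aryl–alkyl coupling. It sets out from acid 4, which with N-hydroxyphthalimide and N,N′-diisopropylcarbodiimide gives the redox-active ester 1,3-dioxoisoindolin-2-yl (3R)-6-methyl-3-(prop-1-en-2-yl)hept-6-enoate F1. Bromide 18 is taken through 19 (t-BuLi) and ZnCl2 to the arylzinc chloride F2. NiCl2·glyme with 4,4′-di-tert-butyl-2,2′-bipyridine in THF/DMF couples F1 with F2 and comes back to the route at 20, replacing steps 4 and 10.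

Step 8 is the second: the SN1 ring closure could be undercut by a pinacol-type hydride shift of the diol or by loss of the aryl bromine in hot acid. The fallback closes the ring by epoxide opening, with one inversion built in. It sets out from 10: step 7 is run with methyl (S)-glycidate and gives, through the hydroxy ester methyl (2S)-3-[3-bromo-2-methoxy-4,6-bis(methoxymethoxy)phenyl]-2-hydroxypropanoate F3, the diol (2S)-1-[3-bromo-2-methoxy-4,6-bis(methoxymethoxy)phenyl]-3-methylbutane-2,3-diol F4. MsCl/Et3N gives the secondary mesylate F5, and K2CO3 in MeOH closes it with inversion to the epoxide (3R)-3-{[3-bromo-2-methoxy-4,6-bis(methoxymethoxy)phenyl]methyl}-2,2-dimethyloxirane F6. HCl in MeOH at 23 °C then removes both MOM groups and lets the ortho phenol open the epoxide at its tertiary carbon (6-endo), coming back to the route at 17.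

Step 10 is the third: a hindered aryllithium has to displace a β-branched primary iodide, and E2 elimination or O-alkylation of the alkoxide could compete. The fallback reverses the polarity and uses a palladium-catalysed Negishi coupling. It sets out from 7, which with zinc dust and LiCl in THF gives the alkylzinc iodide iodido[(2S)-5-methyl-2-(prop-1-en-2-yl)hex-5-en-1-yl]zinc F7. This is coupled with aryl bromide 18 (Pd(OAc)2, 2-dicyclohexylphosphino-2′,6′-bis(dimethylamino)biphenyl, THF/PhMe) and comes back to the route at 20.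

## Further compounds

F1 | step 4 | 1,3-dioxoisoindolin-2-yl (3R)-6-methyl-3-(prop-1-en-2-yl)hept-6-enoate | O=C(ON1C(=O)c2ccccc2C1=O)C[C@@H](CCC(C)=C)C(C)=C
F2 | step 4 | chlorido[(3R)-3-(lithiooxy)-5-methoxy-2,2-dimethyl-7-{[2-(trimethylsilyl)ethoxy]methoxy}-3,4-dihydro-2H-chromen-6-yl]zinc | COc1c([Zn]Cl)c(OCOCC[Si](C)(C)C)cc2OC(C)(C)[C@H](O[Li])Cc12
F3 | step 8 | methyl (2S)-3-[3-bromo-2-methoxy-4,6-bis(methoxymethoxy)phenyl]-2-hydroxypropanoate | COC(=O)[C@@H](O)Cc1c(OCOC)cc(OCOC)c(Br)c1OC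
F4 | step 8 | (2S)-1-[3-bromo-2-methoxy-4,6-bis(methoxymethoxy)phenyl]-3-methylbutane-2,3-diol | CC(C)(O)[C@@H](O)Cc1c(OCOC)cc(OCOC)c(Br)c1OC
F5 | step 8 | (2S)-1-[3-bromo-2-methoxy-4,6-bis(methoxymethoxy)phenyl]-3-hydroxy-3-methylbutan-2-yl methanesulfonate | CC(C)(O)[C@@H](OS(C)(=O)=O)Cc1c(OCOC)cc(OCOC)c(Br)c1OC
F6 | step 8 | (3R)-3-{[3-bromo-2-methoxy-4,6-bis(methoxymethoxy)phenyl]methyl}-2,2-dimethyloxirane | CC1(C)O[C@@H]1Cc1c(OCOC)cc(OCOC)c(Br)c1OC
F7 | step 10 | iodido[(2S)-5-methyl-2-(prop-1-en-2-yl)hex-5-en-1-yl]zinc | I[Zn]C[C@@H](CCC(C)=C)C(C)=C
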